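**Plan**

- Lactone numbering: O1, carbonyl C2, C3 (carries the 3,4,5-trimethoxybenzyl group, ring B), C4 (carries the 4-hydroxy-3,5-dimethoxybenzyl group, ring A), C5H2.
- C4 lies β to the carbonyl and holds the ring's only CH2–O unit. The retrosynthesis therefore cuts C4–C5 and O1–C2 together: C5/O1 become formaldehyde and C2–C3=C4 becomes an (E)-α-benzyl enal made nucleophilic at C4 by a carbene.
- The enal C3=C4 bond is then cut by cross-metathesis into the ring A allylarene and a 2-benzylacrolein. The acrolein goes back by α-methylenation and a Heck reaction to 5-iodo-1,2,3-trimethoxybenzene and allyl alcohol.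
- Forward: one step for the ring A arm, two for the ring B arm, metathesis joins them, the annulation closes the only ring that is built, and hydrogenolysis frees the phenol.
- Stereochemistry: C4 (R) comes from the chiral triazolium carbene choosing the face of C4 that meets formaldehyde. C3 (R) comes from base equilibration to the 3,4-trans lactone, which only C3 can undergo.

Key step: step 5

Assumption: the sense of induction of the aminoindanol-derived carbene for this enal–formaldehyde pairing cannot be predicted with confidence; the (5aS,10bR) triazolium chloride is written, and its equally available (5aR,10bS) mirror image takes its place should the first run deliver the 4S series.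

**Step 1**
Reactants: 1 4-allyl-2,6-dimethoxyphenol
Product: 2 2-(benzyloxy)-1,3-dimethoxy-5-(prop-2-en-1-yl)benzene
Conditions: BnBr (1.1 equiv), K2CO3 (1.5 equiv), DMF, 60 °C
Reagents that add atoms: benzyl bromide, BrCc1ccccc1
Why: Williamson ether synthesis, in which the phenoxide formed by K2CO3 displaces bromide from benzyl bromide by SN2 while the allyl group is untouched by this mild base.

**Step 2**
Reactants: 3 5-iodo-1,2,3-trimethoxybenzene; 4 prop-2-en-1-ol (allyl alcohol)
Product: 5 3-(3,4,5-trimethoxyphenyl)propanal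
Conditions: Pd(OAc)2 (3 mol%), Bu4NCl (1.0 equiv), NaHCO3 (2.5 equiv), DMF, 45 °C
Reagents that add atoms: none
Why: Mizoroki–Heck reaction under ligand-free phase-transfer conditions, in which the arylpalladium iodide adds to allyl alcohol with the aryl group at the terminal carbon and β-hydride elimination toward the carbinol carbon delivers the saturated aldehyde instead of a cinnamyl alcohol.

**Step 3**
Reactants: 5 3-(3,4,5-trimethoxyphenyl)propanal; 6 formaldehyde (37% aqueous solution)
Product: 7 2-[(3,4,5-trimethoxyphenyl)methyl]prop-2-enal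
Conditions: 37% aq. CH2O (1.2 equiv), pyrrolidine (10 mol%), propionic acid (10 mol%), iPrOH, 45 °C
Reagents that add atoms: none
Why: Amine-catalysed α-methylenation (Mannich condensation followed by elimination of the amine), a standard transformation of 3-arylpropanals in which the pyrrolidine enamine of 5 adds to the iminium ion of formaldehyde and loss of pyrrolidine leaves the 1,1-disubstituted enal.

**Step 4**
Reactants: 2 2-(benzyloxy)-1,3-dimethoxy-5-(prop-2-en-1-yl)benzene; 7 2-[(3,4,5-trimethoxyphenyl)methyl]prop-2-enal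
Product: 8 (2E)-4-[4-(benzyloxy)-3,5-dimethoxyphenyl]-2-[(3,4,5-trimethoxyphenyl)methyl]but-2-enal
Conditions: 2 (2.0 equiv), second-generation Hoveyda–Grubbs catalyst RuCl2(H2IMes)(=CH-C6H4-2-OiPr) (5 mol%), 1,4-benzoquinone (10 mol%), CH2Cl2, 40 °C
Reagents that add atoms: none
Why: Olefin cross-metathesis between a fast-dimerising terminal alkene and a 2-substituted acrolein that does not homodimerise, as established for methacrolein and 2-ethylacrolein, which should give the trisubstituted enal as the thermodynamically preferred E isomer (CH2Ar trans to CHO) that no longer re-enters metathesis, with benzoquinone suppressing allyl-to-propenyl isomerisation.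

**Step 5**
Reactants: 8 (2E)-4-[4-(benzyloxy)-3,5-dimethoxyphenyl]-2-[(3,4,5-trimethoxyphenyl)methyl]but-2-enal; 6 formaldehyde (released in the flask from paraformaldehyde)
Product: 10 (3R,4R)-4-{[4-(benzyloxy)-3,5-dimethoxyphenyl]methyl}-3-[(3,4,5-trimethoxyphenyl)methyl]oxolan-2-one, via cis lactone 9 (not isolated)
Conditions: (5aS,10bR)-2-mesityl-5a,10b-dihydro-4H,6H-indeno[2,1-b][1,2,4]triazolo[4,3-d][1,4]oxazin-2-ium chloride (10 mol%), DBU (15 mol%), paraformaldehyde (3 equiv CH2O), THF, 40 °C; then filter, evaporate, DBU (1.0 equiv), toluene, 80 °C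
Reagents that add atoms: none
Why: Proposed new method: the free carbene adds to the aldehyde carbon C2 of 8 and proton transfer gives the extended Breslow intermediate, whose β-carbon C4 attacks formaldehyde (C4–C5), after which protonation at C3 turns the enol azolium into an acyl azolium that the C5 alkoxide acylates (O1–C2) with release of the carbene. The closest known reaction type is the carbene-catalysed homoenolate annulation of β-substituted enals with aldehydes to γ-butyrolactones, which has not been shown for an α-branched enal paired with formaldehyde. The lactone closes by 5-exo-trig acyl substitution of the alkoxide on the acyl azolium. C4 is controlled by the aminoindanol-derived triazolylidene, which shields one face of the planar homoenolate so that formaldehyde adds to the other, whereas C3 is set only in part on protonation and is then brought to the 3,4-trans arrangement by DBU, the thermodynamic preference of the two benzyl groups for trans being the controlling element because C3 alone can epimerise. The step needs attack through C4 and not through the acyl-anion carbon, and cross reaction instead of enal self-annulation; the N-mesityl carbene and the α-benzyl group crowd C2, the α-branched enal carbonyl is a poor acceptor, formaldehyde is the most electrophilic and least hindered partner present, and the single E geometry from step 4 gives one homoenolate geometry.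

**Step 6**
Reactants: 10 (3R,4R)-4-{[4-(benzyloxy)-3,5-dimethoxyphenyl]methyl}-3-[(3,4,5-trimethoxyphenyl)methyl]oxolan-2-one
Product: 11 (3R,4R)-4-[(4-hydroxy-3,5-dimethoxyphenyl)methyl]-3-[(3,4,5-trimethoxyphenyl)methyl]oxolan-2-one (CNP0118453.1)
Conditions: H2 (1 atm), 10% Pd/C, EtOAc–EtOH, rt
Reagents that add atoms: none
Why: Hydrogenolysis of the benzyl aryl ether over palladium on carbon, under neutral conditions that leave the lactone, the aryl methyl ethers and both stereocentres untouched.

**Compound list**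

1 | 4-allyl-2,6-dimethoxyphenol | C=CCc1cc(OC)c(O)c(OC)c1 | starting material
2 | 2-(benzyloxy)-1,3-dimethoxy-5-(prop-2-en-1-yl)benzene | C=CCc1cc(OC)c(OCc2ccccc2)c(OC)c1 | intermediate
3 | 5-iodo-1,2,3-trimethoxybenzene | COc1cc(I)cc(OC)c1OC | starting material
4 | prop-2-en-1-ol (allyl alcohol) | C=CCO | starting material
5 | 3-(3,4,5-trimethoxyphenyl)propanal | O=CCCc1cc(OC)c(OC)c(OC)c1 | intermediate
6 | formaldehyde (aqueous solution in step 3, paraformaldehyde in step 5) | C=O | starting material
7 | 2-[(3,4,5-trimethoxyphenyl)methyl]prop-2-enal | C=C(C=O)Cc1cc(OC)c(OC)c(OC)c1 | intermediate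
8 | (2E)-4-[4-(benzyloxy)-3,5-dimethoxyphenyl]-2-[(3,4,5-trimethoxyphenyl)methyl]but-2-enal | O=C/C(Cc1cc(OC)c(OC)c(OC)c1)=C/Cc1cc(OC)c(OCc2ccccc2)c(OC)c1 | intermediate
9 | (3S,4R)-4-{[4-(benzyloxy)-3,5-dimethoxyphenyl]methyl}-3-[(3,4,5-trimethoxyphenyl)methyl]oxolan-2-one (cis lactone, C3 epimer formed in part, not isolated) | O=C1OC[C@H](Cc2cc(OC)c(OCc3ccccc3)c(OC)c2)[C@@H]1Cc1cc(OC)c(OC)c(OC)c1 | intermediate
10 | (3R,4R)-4-{[4-(benzyloxy)-3,5-dimethoxyphenyl]methyl}-3-[(3,4,5-trimethoxyphenyl)methyl]oxolan-2-one | O=C1OC[C@H](Cc2cc(OC)c(OCc3ccccc3)c(OC)c2)[C@H]1Cc1cc(OC)c(OC)c(OC)c1 | intermediate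
11 | (3R,4R)-4-[(4-hydroxy-3,5-dimethoxyphenyl)methyl]-3-[(3,4,5-trimethoxyphenyl)methyl]oxolan-2-one | COc1cc(C[C@H]2COC(=O)[C@@H]2Cc2cc(OC)c(OC)c(OC)c2)cc(OC)c1O | target

**Totals**

Total step count: 6.
Longest linear sequence: 5 steps (steps 2, 3, 4, 5, 6, from 3 and 4).

**Steps most likely to fail**

1. Step 5 (the proposed new method). Several things may go wrong:
   - The carbene may be diverted into acyl-anion chemistry, either hydroxymethylation at C2 or self-condensation of formaldehyde.
   - Breslow formation on the α-branched enal may be too slow to compete with base-induced migration of the double bond into conjugation with ring A.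
   - Facial selectivity at C4 toward so small an electrophile may be poor.

   The fallback uses known chemistry, sets out from 2 and comes back at 10. Hydroboration–oxidation of 2 (9-BBN, THF; NaOH, H2O2) should give 3-[4-(benzyloxy)-3,5-dimethoxyphenyl]propan-1-ol F1. Oxidation (TEMPO, 2,2,6,6-tetramethylpiperidin-1-oxyl, catalytic, PhI(OAc)2, MeCN–water) should give 3-[4-(benzyloxy)-3,5-dimethoxyphenyl]propanoic acid F2. Its mixed pivalic anhydride (PivCl, Et3N, LiCl) acylates (4S)-4-benzyl-1,3-oxazolidin-2-one to (4S)-4-benzyl-3-{3-[4-(benzyloxy)-3,5-dimethoxyphenyl]propanoyl}-1,3-oxazolidin-2-one F3. Evans alkylation of the sodium enolate (NaN(SiMe3)2, THF, −78 °C) with tert-butyl bromoacetate, on the face away from the auxiliary benzyl group, should give tert-butyl (3R)-4-[(4S)-4-benzyl-2-oxo-1,3-oxazolidin-3-yl]-3-{[4-(benzyloxy)-3,5-dimethoxyphenyl]methyl}-4-oxobutanoate F4. Reductive removal of the auxiliary (LiBH4, THF, one equivalent of MeOH, 0 °C) gives tert-butyl (3R)-3-{[4-(benzyloxy)-3,5-dimethoxyphenyl]methyl}-4-hydroxybutanoate F5. Acid (p-TsOH·H2O, catalytic, toluene, 80 °C) closes this to (4R)-4-{[4-(benzyloxy)-3,5-dimethoxyphenyl]methyl}oxolan-2-one F6. Deprotonation (LiN(SiMe3)2, THF, −78 °C) and alkylation with 3,4,5-trimethoxybenzyl bromide, which enters anti to the C4 substituent, then gives 10.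

2. Step 4. Turnover at the 1,1-disubstituted acrolein may be too slow, so that homodimerisation of the allylarene and ruthenium hydride-induced allyl-to-propenyl isomerisation use up 2 before the cross product forms.

   The fallback replaces metathesis by carbonyl olefination, sets out from 2 and comes back at 8. Lemieux–Johnson cleavage of 2 (OsO4 catalytic, NaIO4, 2,6-lutidine, dioxane–water) should give 2-[4-(benzyloxy)-3,5-dimethoxyphenyl]acetaldehyde F7, to be used at once. Separately, ethyl (triphenylphosphoranylidene)acetate is alkylated with 3,4,5-trimethoxybenzyl bromide (CHCl3, reflux) to racemic [1-ethoxy-1-oxo-3-(3,4,5-trimethoxyphenyl)propan-2-yl]triphenylphosphonium bromide F8. Aqueous NaOH converts this to ethyl 3-(3,4,5-trimethoxyphenyl)-2-(triphenyl-λ5-phosphanylidene)propanoate F9. Wittig reaction of F7 with F9 (CH2Cl2, rt, base-free) should give ethyl (2E)-4-[4-(benzyloxy)-3,5-dimethoxyphenyl]-2-[(3,4,5-trimethoxyphenyl)methyl]but-2-enoate F10. Reduction (iBu2AlH, CH2Cl2, −78 °C) gives (2E)-4-[4-(benzyloxy)-3,5-dimethoxyphenyl]-2-[(3,4,5-trimethoxyphenyl)methyl]but-2-en-1-ol F11. Allylic oxidation (MnO2, CH2Cl2, rt) then returns 8.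

3. Step 2. Insertion may lose regiocontrol (aryl at the internal carbon), the product aldehyde may self-condense under the basic conditions, and palladium black may deposit before conversion is complete.

   The fallback builds the three-carbon chain at the ester oxidation level, sets out from 3 and comes back at 5. Mizoroki–Heck coupling of 3 with ethyl acrylate (Pd(OAc)2, P(o-tol)3, Et3N, DMF, 90 °C) should give ethyl (2E)-3-(3,4,5-trimethoxyphenyl)prop-2-enoate F12. Hydrogenation (H2, 10% Pd/C, EtOAc) gives ethyl 3-(3,4,5-trimethoxyphenyl)propanoate F13. Partial reduction (iBu2AlH, 1.05 equiv, toluene, −78 °C) gives 5.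

**Further compounds**

F1 | step 5 | 3-[4-(benzyloxy)-3,5-dimethoxyphenyl]propan-1-ol | OCCCc1cc(OC)c(OCc2ccccc2)c(OC)c1
F2 | step 5 | 3-[4-(benzyloxy)-3,5-dimethoxyphenyl]propanoic acid | OC(=O)CCc1cc(OC)c(OCc2ccccc2)c(OC)c1
F3 | step 5 | (4S)-4-benzyl-3-{3-[4-(benzyloxy)-3,5-dimethoxyphenyl]propanoyl}-1,3-oxazolidin-2-one | O=C(CCc1cc(OC)c(OCc2ccccc2)c(OC)c1)N1C(=O)OC[C@@H]1Cc1ccccc1
F4 | step 5 | tert-butyl (3R)-4-[(4S)-4-benzyl-2-oxo-1,3-oxazolidin-3-yl]-3-{[4-(benzyloxy)-3,5-dimethoxyphenyl]methyl}-4-oxobutanoate | CC(C)(C)OC(=O)C[C@@H](Cc1cc(OC)c(OCc2ccccc2)c(OC)c1)C(=O)N1C(=O)OC[C@@H]1Cc1ccccc1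
F5 | step 5 | tert-butyl (3R)-3-{[4-(benzyloxy)-3,5-dimethoxyphenyl]methyl}-4-hydroxybutanoate | CC(C)(C)OC(=O)C[C@@H](Cc1cc(OC)c(OCc2ccccc2)c(OC)c1)CO
F6 | step 5 | (4R)-4-{[4-(benzyloxy)-3,5-dimethoxyphenyl]methyl}oxolan-2-one | O=C1C[C@@H](Cc2cc(OC)c(OCc3ccccc3)c(OC)c2)CO1
F7 | step 4 | 2-[4-(benzyloxy)-3,5-dimethoxyphenyl]acetaldehyde | O=CCc1cc(OC)c(OCc2ccccc2)c(OC)c1
F8 | step 4 | [1-ethoxy-1-oxo-3-(3,4,5-trimethoxyphenyl)propan-2-yl]triphenylphosphonium bromide (racemic) | CCOC(=O)C(Cc1cc(OC)c(OC)c(OC)c1)[P+](c1ccccc1)(c1ccccc1)c1ccccc1.[Br-]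
F9 | step 4 | ethyl 3-(3,4,5-trimethoxyphenyl)-2-(triphenyl-λ5-phosphanylidene)propanoate | CCOC(=O)C(Cc1cc(OC)c(OC)c(OC)c1)=P(c1ccccc1)(c1ccccc1)c1ccccc1
F10 | step 4 | ethyl (2E)-4-[4-(benzyloxy)-3,5-dimethoxyphenyl]-2-[(3,4,5-trimethoxyphenyl)methyl]but-2-enoate | CCOC(=O)/C(Cc1cc(OC)c(OC)c(OC)c1)=C/Cc1cc(OC)c(OCc2ccccc2)c(OC)c1
F11 | step 4 | (2E)-4-[4-(benzyloxy)-3,5-dimethoxyphenyl]-2-[(3,4,5-trimethoxyphenyl)methyl]but-2-en-1-ol | OC/C(Cc1cc(OC)c(OC)c(OC)c1)=C/Cc1cc(OC)c(OCc2ccccc2)c(OC)c1
F12 | step 2 | ethyl (2E)-3-(3,4,5-trimethoxyphenyl)prop-2-enoate | CCOC(=O)/C=C/c1cc(OC)c(OC)c(OC)c1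
F13 | step 2 | ethyl 3-(3,4,5-trimethoxyphenyl)propanoate | CCOC(=O)CCc1cc(OC)c(OC)c(OC)c1
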